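The flavanone is disconnected at the C4–C4a bond of ring C. Ring A is a phloroglucinol in which the two carbons ortho to the ether oxygen O1 are equivalent, so an acyl cation tethered through C2–C3 can close onto only one position and delivers the C5 and C7 oxygens where they belong. A single intramolecular Friedel–Crafts acylation therefore forms C4–C4a and ring C without touching any stereocentre. Its precursor is a (3S)-3-aryl-3-[3,5-bis(benzyloxy)phenoxy]propanoic acid whose ring B already carries the (R,R)-arylglycerol ether as a bis-silyl ether; the C2 configuration is set beforehand by asymmetric β-borylation–oxidation and Mitsunobu inversion.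

Key step: step 10

Assumption: 3,5-bis(benzyloxy)phenol and 4-(benzyloxy)benzoyl chloride are purchased; the catalyst antipodes named in steps 3 and 7 follow the accepted models for aryl-ketone transfer hydrogenation and cinnamate β-borylation, the configurations of 6 and 12 would be confirmed by MTPA-ester analysis, and the antipodal catalyst would be used if the sense proved opposite.

Shorthand in names: SC = (1R,2R)-1-[4-(benzyloxy)phenyl]-1,3-bis[(tert-butyldimethylsilyl)oxy]propan-2-yl, bound through its C2 to the oxygen at C4 of the 3,5-dimethoxyphenyl ring (ring B); TBS = tert-butyldimethylsilyl; Bn = benzyl.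

Step 1
Reactants: 1 4-bromo-2,6-dimethoxyphenol; 2 ethyl bromoacetate
Product: 3 ethyl 2-(4-bromo-2,6-dimethoxyphenoxy)acetate
Conditions: K2CO3, acetone, reflux
Reagents that add atoms: none
Why: Williamson ether synthesis; the phenoxide displaces the activated primary bromide by SN2 and no other electrophilic site is present.

Step 2
Reactants: 3 ethyl 2-(4-bromo-2,6-dimethoxyphenoxy)acetate; 4 4-(benzyloxy)benzoyl chloride
Product: 5 ethyl (2RS)-3-[4-(benzyloxy)phenyl]-2-(4-bromo-2,6-dimethoxyphenoxy)-3-oxopropanoate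
Conditions: LiN(SiMe3)2 (2 equiv), 3 (2 equiv), THF, −78 °C; then 4 (1 equiv), −78 → 0 °C; 1 M HCl quench (excess 3 recovered)
Reagents that add atoms: none
Why: Claisen-type C-acylation of the lithium ester enolate by the aroyl chloride, the second equivalent of enolate taking up the acidic proton of the β-keto ester; the α-centre is left racemic on purpose because step 3 epimerises and resolves it.

Step 3
Reactants: 5 ethyl (2RS)-3-[4-(benzyloxy)phenyl]-2-(4-bromo-2,6-dimethoxyphenoxy)-3-oxopropanoate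
Product: 6 ethyl (2S,3R)-3-[4-(benzyloxy)phenyl]-2-(4-bromo-2,6-dimethoxyphenoxy)-3-hydroxypropanoate
Conditions: RuCl[(S,S)-TsDPEN](p-cymene) (cat.), HCO2H/Et3N (5:2), CH2Cl2, 30 °C
Reagents that add atoms: none
Why: Noyori asymmetric transfer hydrogenation under dynamic kinetic resolution; the (S,S)-catalyst should set the carbinol carbon as 3R, while amine-mediated epimerisation of the doubly activated C2–H funnels both enantiomers of 5 into the syn (2S,3R) isomer, as established for α-alkoxy β-keto esters.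

Step 4
Reactants: 6 ethyl (2S,3R)-3-[4-(benzyloxy)phenyl]-2-(4-bromo-2,6-dimethoxyphenoxy)-3-hydroxypropanoate
Product: 7 (1R,2R)-1-[4-(benzyloxy)phenyl]-2-(4-bromo-2,6-dimethoxyphenoxy)propane-1,3-diol
Conditions: LiBH4, THF, 0 °C → rt; aq NH4Cl
Reagents that add atoms: none
Why: Chemoselective hydride reduction of the ester, sparing aryl bromide and benzyl ether; no stereocentre is touched, and the C2 descriptor changes from S to R only because CH2OH ranks below the carbinol carbon.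

Step 5
Reactants: 7 (1R,2R)-1-[4-(benzyloxy)phenyl]-2-(4-bromo-2,6-dimethoxyphenoxy)propane-1,3-diol
Product: 8 (1R,2R)-1-[4-(benzyloxy)phenyl]-2-(4-bromo-2,6-dimethoxyphenoxy)-1,3-bis[(tert-butyldimethylsilyl)oxy]propane (SC–O-aryl bromide)
Conditions: TBSOTf, 2,6-lutidine, CH2Cl2, 0 °C
Reagents that add atoms: tert-butyldimethylsilyl trifluoromethanesulfonate, CC(C)(C)[Si](C)(C)OS(=O)(=O)C(F)(F)F
Why: Silylation of both hydroxyls with the reactive silyl triflate, which also reaches the hindered benzylic secondary alcohol; the two TBS ethers are non-chelating and should survive the later Lewis acid where an acetonide would not.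

Step 6
Reactants: 8 SC–O-aryl bromide; 9 methyl acrylate
Product: 10 methyl (2E)-3-[3,5-dimethoxy-4-(SC-oxy)phenyl]prop-2-enoate
Conditions: Pd(OAc)2, P(o-tol)3, Et3N, DMF, 100 °C
Reagents that add atoms: none
Why: Mizoroki–Heck reaction of an unhindered aryl bromide with an acrylate; syn insertion followed by syn β-hydride elimination gives the E-cinnamate, and silyl and benzyl ethers are inert.

Step 7
Reactants: 10 methyl (2E)-3-[3,5-dimethoxy-4-(SC-oxy)phenyl]prop-2-enoate
Product: 12 methyl (3R)-3-[3,5-dimethoxy-4-(SC-oxy)phenyl]-3-hydroxypropanoate, via β-boryl ester 11 (not isolated)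
Conditions: CuCl, NaOtBu, (S)-1-[(Rp)-2-(diphenylphosphino)ferrocenyl]ethyldicyclohexylphosphine, B2pin2, MeOH, THF, rt; then NaBO3·4H2O, THF/H2O, rt
Reagents that add atoms: bis(pinacolato)diboron, CC1(C)OB(OC1(C)C)B1OC(C)(C)C(C)(C)O1 (boryl group of 11); sodium perborate, [Na+].[Na+].O[B-]1(O)OO[B-](O)(O)OO1 (hydroxyl oxygen of 12)
Why: Copper-catalysed asymmetric conjugate borylation of a cinnamate followed by stereoretentive C–B oxidation; the chiral bisphosphine–copper boryl complex selects the alkene face, so the new benzylic centre (3R) is under catalyst control and is unaffected by the remote side-chain centres.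

Step 8
Reactants: 12 methyl (3R)-3-[3,5-dimethoxy-4-(SC-oxy)phenyl]-3-hydroxypropanoate; 13 3,5-bis(benzyloxy)phenol
Product: 14 methyl (3S)-3-[3,5-bis(benzyloxy)phenoxy]-3-[3,5-dimethoxy-4-(SC-oxy)phenyl]propanoate
Conditions: PPh3, DIAD, toluene, 0 °C → rt
Reagents that add atoms: none
Why: Mitsunobu etherification; the phenol (pKa about 9–10) displaces the alkoxyphosphonium by SN2, inverting 3R to 3S, and the non-polar solvent and the only weakly donating ring B (two meta methoxy groups, a twisted para ether) disfavour benzylic ion-pair leakage.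

Step 9
Reactants: 14 methyl (3S)-3-[3,5-bis(benzyloxy)phenoxy]-3-[3,5-dimethoxy-4-(SC-oxy)phenyl]propanoate
Product: 15 (3S)-3-[3,5-bis(benzyloxy)phenoxy]-3-[3,5-dimethoxy-4-(SC-oxy)phenyl]propanoic acid
Conditions: Me3SnOH, ClCH2CH2Cl, 70 °C; cold 0.1 M HCl wash
Reagents that add atoms: trimethyltin hydroxide, C[Sn](C)(C)O
Why: Trimethyltin hydroxide ester hydrolysis proceeds by hydroxide delivery to the carbonyl under essentially neutral conditions, so E1cB loss of the β-aryloxide and silyl cleavage are avoided and C3 is untouched.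

Step 10
Reactants: 15 (3S)-3-[3,5-bis(benzyloxy)phenoxy]-3-[3,5-dimethoxy-4-(SC-oxy)phenyl]propanoic acid
Product: 17 (2S)-5,7-bis(benzyloxy)-2-[3,5-dimethoxy-4-(SC-oxy)phenyl]-2,3-dihydro-4H-chromen-4-one, via acid chloride 16 (not isolated)
Conditions: 1-chloro-N,N,2-trimethylprop-1-en-1-amine, CH2Cl2, 0 °C; then SnCl4 (2.2 equiv), CH2Cl2, −78 °C, short reaction time; cold aq NaHCO3 quench
Reagents that add atoms: 1-chloro-N,N,2-trimethylprop-1-en-1-amine, CC(C)=C(Cl)N(C)C (chlorine of 16 only; no reagent atom remains in 17)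
Why: The α-chloroenamine converts the acid into acyl chloride 16 without releasing HCl, and SnCl4 then generates the acylium ion (or its tight ion pair), which is attacked by a ring-A carbon ortho to the ether oxygen O1; proton loss from the arenium ion restores aromaticity and gives the C4 aryl ketone. The closest known reaction type is the intramolecular Friedel–Crafts acylation of 3-aryloxy- and 3-aryl-3-aryloxypropanoyl chlorides to chroman-4-ones and flavanones. Ring C closes in a 6-exo mode at the acylium carbon, with the C≡O unit outside the new ring and the C4a–C8a arene bond inside it. No stereocentre is created, and C2 keeps the S configuration from step 8 because none of its bonds is broken, provided the reaction is run cold and briefly so that ionisation of the benzylic C2–O1 bond and β-elimination of the aryloxide cannot compete. Regioselectivity is secured by the substrate: the two carbons ortho to O1 are equivalent by rotation about the O1–aryl bond, the carbon between the two benzyloxy groups cannot reach the tether, and the phloroglucinol triether ring is far more nucleophilic than ring B or the 4-benzyloxyphenyl ring, which could only close strained or large rings. The non-chelating TBS ethers and the benzyl ethers should not ionise with SnCl4 at −78 °C.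

Step 11
Reactants: 17 (2S)-5,7-bis(benzyloxy)-2-[3,5-dimethoxy-4-(SC-oxy)phenyl]-2,3-dihydro-4H-chromen-4-one
Product: 18 (2S)-5,7-bis(benzyloxy)-2-[4-({(1R,2R)-1-[4-(benzyloxy)phenyl]-1,3-dihydroxypropan-2-yl}oxy)-3,5-dimethoxyphenyl]-2,3-dihydro-4H-chromen-4-one
Conditions: HF·pyridine, pyridine, THF, 0 °C → rt
Reagents that add atoms: none
Why: Fluoride-driven desilylation of both TBS ethers under buffered, mildly acidic conditions, chosen over basic fluoride so that ring C is not opened to the chalcone (which would racemise C2); the phenol is still benzylated, so the benzylic alcohol cannot form a quinone methide.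

Step 12
Reactants: 18 (2S)-5,7-bis(benzyloxy)-2-[4-({(1R,2R)-1-[4-(benzyloxy)phenyl]-1,3-dihydroxypropan-2-yl}oxy)-3,5-dimethoxyphenyl]-2,3-dihydro-4H-chromen-4-one
Product: 19 (2S)-2-[4-({(1R,2R)-1,3-dihydroxy-1-(4-hydroxyphenyl)propan-2-yl}oxy)-3,5-dimethoxyphenyl]-5,7-dihydroxy-2,3-dihydro-4H-chromen-4-one (target)
Conditions: H2 (1 atm), palladium on carbon (Pd/C), EtOAc/EtOH, rt
Reagents that add atoms: none
Why: Heterogeneous hydrogenolysis of the three O-benzyl ethers in a neutral solvent, stopped at complete debenzylation, should leave the ketone, the benzylic C7 hydroxyl and the benzylic C2–O1 bond intact.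

Compound list
1 | 4-bromo-2,6-dimethoxyphenol | COc1cc(Br)cc(OC)c1O | starting material
2 | ethyl bromoacetate | CCOC(=O)CBr | starting material
3 | ethyl 2-(4-bromo-2,6-dimethoxyphenoxy)acetate | CCOC(=O)COc1c(OC)cc(Br)cc1OC | intermediate
4 | 4-(benzyloxy)benzoyl chloride | O=C(Cl)c1ccc(OCc2ccccc2)cc1 | starting material
5 | ethyl (2RS)-3-[4-(benzyloxy)phenyl]-2-(4-bromo-2,6-dimethoxyphenoxy)-3-oxopropanoate | CCOC(=O)C(Oc1c(OC)cc(Br)cc1OC)C(=O)c1ccc(OCc2ccccc2)cc1 | intermediate
6 | ethyl (2S,3R)-3-[4-(benzyloxy)phenyl]-2-(4-bromo-2,6-dimethoxyphenoxy)-3-hydroxypropanoate | COc1cc(Br)cc(OC)c1O[C@H](C(=O)OCC)[C@H](O)c1ccc(OCc2ccccc2)cc1 | intermediate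
7 | (1R,2R)-1-[4-(benzyloxy)phenyl]-2-(4-bromo-2,6-dimethoxyphenoxy)propane-1,3-diol | COc1cc(Br)cc(OC)c1O[C@H](CO)[C@H](O)c1ccc(OCc2ccccc2)cc1 | intermediate
8 | (1R,2R)-1-[4-(benzyloxy)phenyl]-2-(4-bromo-2,6-dimethoxyphenoxy)-1,3-bis[(tert-butyldimethylsilyl)oxy]propane | COc1cc(Br)cc(OC)c1O[C@H](CO[Si](C)(C)C(C)(C)C)[C@H](O[Si](C)(C)C(C)(C)C)c1ccc(OCc2ccccc2)cc1 | intermediate
9 | methyl acrylate | C=CC(=O)OC | starting material
10 | methyl (2E)-3-[4-({(1R,2R)-1-[4-(benzyloxy)phenyl]-1,3-bis[(tert-butyldimethylsilyl)oxy]propan-2-yl}oxy)-3,5-dimethoxyphenyl]prop-2-enoate | COC(=O)/C=C/c1cc(OC)c(O[C@H](CO[Si](C)(C)C(C)(C)C)[C@H](O[Si](C)(C)C(C)(C)C)c2ccc(OCc3ccccc3)cc2)c(OC)c1 | intermediate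
11 | methyl (3R)-3-[4-({(1R,2R)-1-[4-(benzyloxy)phenyl]-1,3-bis[(tert-butyldimethylsilyl)oxy]propan-2-yl}oxy)-3,5-dimethoxyphenyl]-3-(4,4,5,5-tetramethyl-1,3,2-dioxaborolan-2-yl)propanoate | COc1cc([C@H](B2OC(C)(C)C(C)(C)O2)CC(=O)OC)cc(OC)c1O[C@H](CO[Si](C)(C)C(C)(C)C)[C@H](O[Si](C)(C)C(C)(C)C)c1ccc(OCc2ccccc2)cc1 | intermediate (not isolated)
12 | methyl (3R)-3-[4-({(1R,2R)-1-[4-(benzyloxy)phenyl]-1,3-bis[(tert-butyldimethylsilyl)oxy]propan-2-yl}oxy)-3,5-dimethoxyphenyl]-3-hydroxypropanoate | COc1cc([C@H](O)CC(=O)OC)cc(OC)c1O[C@H](CO[Si](C)(C)C(C)(C)C)[C@H](O[Si](C)(C)C(C)(C)C)c1ccc(OCc2ccccc2)cc1 | intermediate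
13 | 3,5-bis(benzyloxy)phenol | Oc1cc(OCc2ccccc2)cc(OCc2ccccc2)c1 | starting material
14 | methyl (3S)-3-[3,5-bis(benzyloxy)phenoxy]-3-[4-({(1R,2R)-1-[4-(benzyloxy)phenyl]-1,3-bis[(tert-butyldimethylsilyl)oxy]propan-2-yl}oxy)-3,5-dimethoxyphenyl]propanoate | COc1cc([C@@H](Oc2cc(OCc3ccccc3)cc(OCc3ccccc3)c2)CC(=O)OC)cc(OC)c1O[C@H](CO[Si](C)(C)C(C)(C)C)[C@H](O[Si](C)(C)C(C)(C)C)c1ccc(OCc2ccccc2)cc1 | intermediate
15 | (3S)-3-[3,5-bis(benzyloxy)phenoxy]-3-[4-({(1R,2R)-1-[4-(benzyloxy)phenyl]-1,3-bis[(tert-butyldimethylsilyl)oxy]propan-2-yl}oxy)-3,5-dimethoxyphenyl]propanoic acid | COc1cc([C@@H](Oc2cc(OCc3ccccc3)cc(OCc3ccccc3)c2)CC(=O)O)cc(OC)c1O[C@H](CO[Si](C)(C)C(C)(C)C)[C@H](O[Si](C)(C)C(C)(C)C)c1ccc(OCc2ccccc2)cc1 | intermediate (key-step precursor)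
16 | (3S)-3-[3,5-bis(benzyloxy)phenoxy]-3-[4-({(1R,2R)-1-[4-(benzyloxy)phenyl]-1,3-bis[(tert-butyldimethylsilyl)oxy]propan-2-yl}oxy)-3,5-dimethoxyphenyl]propanoyl chloride | COc1cc([C@@H](Oc2cc(OCc3ccccc3)cc(OCc3ccccc3)c2)CC(=O)Cl)cc(OC)c1O[C@H](CO[Si](C)(C)C(C)(C)C)[C@H](O[Si](C)(C)C(C)(C)C)c1ccc(OCc2ccccc2)cc1 | intermediate (not isolated)
17 | (2S)-5,7-bis(benzyloxy)-2-[4-({(1R,2R)-1-[4-(benzyloxy)phenyl]-1,3-bis[(tert-butyldimethylsilyl)oxy]propan-2-yl}oxy)-3,5-dimethoxyphenyl]-2,3-dihydro-4H-chromen-4-one | COc1cc([C@@H]2CC(=O)c3c(OCc4ccccc4)cc(OCc4ccccc4)cc3O2)cc(OC)c1O[C@H](CO[Si](C)(C)C(C)(C)C)[C@H](O[Si](C)(C)C(C)(C)C)c1ccc(OCc2ccccc2)cc1 | intermediate (key-step product)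
18 | (2S)-5,7-bis(benzyloxy)-2-[4-({(1R,2R)-1-[4-(benzyloxy)phenyl]-1,3-dihydroxypropan-2-yl}oxy)-3,5-dimethoxyphenyl]-2,3-dihydro-4H-chromen-4-one | COc1cc([C@@H]2CC(=O)c3c(OCc4ccccc4)cc(OCc4ccccc4)cc3O2)cc(OC)c1O[C@H](CO)[C@H](O)c1ccc(OCc2ccccc2)cc1 | intermediate
19 | (2S)-2-[4-({(1R,2R)-1,3-dihydroxy-1-(4-hydroxyphenyl)propan-2-yl}oxy)-3,5-dimethoxyphenyl]-5,7-dihydroxy-2,3-dihydro-4H-chromen-4-one | COc1cc([C@@H]2CC(=O)c3c(O)cc(O)cc3O2)cc(OC)c1O[C@H](CO)[C@H](O)c1ccc(O)cc1 | target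

Total step count: 12
Longest linear sequence: 12 steps (1 → 19)

Steps most likely to fail

1. Step 10 (key step). What may go wrong: the Lewis acid ionises the benzylic C2–O1 bond, or the aryloxide is eliminated from the acyl chloride before ring closure. Either process erodes the C2 configuration, and silyl groups may be partly lost as well. Fallback, setting out from 8 and returning at 17: ring C is closed at the O1–C2 bond instead. Bromide 8 is lithiated (n-BuLi, THF, −78 °C) and formylated with DMF to give the aldehyde F1. Claisen–Schmidt condensation of F1 with purchased 1-[2,4-bis(benzyloxy)-6-hydroxyphenyl]ethan-1-one (CC(=O)c1c(O)cc(OCc2ccccc2)cc1OCc1ccccc1; KOH, EtOH/THF, rt) should give the 2′-hydroxychalcone F2. Heating F2 with NaOAc in EtOH should close ring C by intramolecular oxa-Michael addition, giving 17 together with its (2R)-epimer F3. The two are diastereomers and would be separated by preparative HPLC, after which 17 re-enters at step 11.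

2. Step 8. What may go wrong: the β-hydroxy ester dehydrates to cinnamate 10 by E1cB-type elimination at the alkoxyphosphonium stage (10 could be recycled through step 7), and inversion fidelity is partly lost through benzylic ion pairing. Fallback, setting out from 12 and returning at 15: the acidic α-hydrogens are removed before the substitution. LiBH4 reduction of 12 should give the 1,3-diol F4, and selective acylation of its primary hydroxyl (pivaloyl chloride, pyridine, 0 °C) the pivalate F5. Mitsunobu etherification of F5 with 13 (PPh3, DIAD, toluene) should give the inverted (S)-aryl ether F6, now without an elimination pathway. DIBAL-H (CH2Cl2, −78 °C) removes the pivalate to give the primary alcohol F7, and TEMPO/PhI(OAc)2 in MeCN/H2O oxidises F7 to acid 15, which re-enters at step 10.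

3. Step 3. What may go wrong: C2 epimerises too slowly relative to hydride transfer, or facial discrimination is poor next to the bulky 2,6-dimethoxyaryloxy group, giving low diastereo- or enantioselectivity. Fallback, setting out from 3 and returning at 7: an auxiliary-controlled aldol sets both centres. Saponification of 3 (LiOH, THF/H2O; HCl) gives the aryloxyacetic acid F8. Activation as the pivaloyl mixed anhydride and N-acylation of (S)-4-benzyl-1,3-oxazolidin-2-one (pivaloyl chloride, Et3N, LiCl, THF) gives the imide F9. Its Z-boron enolate (Bu2BOTf, iPr2NEt, CH2Cl2, −78 °C) should add to purchased 4-(benzyloxy)benzaldehyde (O=Cc1ccc(OCc2ccccc2)cc1) in an Evans syn-aldol reaction to give the (2S,3R) adduct F10. LiBH4 in THF/MeOH cleaves the auxiliary reductively and gives diol 7 directly, which re-enters at step 5.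

Further compounds
F1 | step 10 | 4-({(1R,2R)-1-[4-(benzyloxy)phenyl]-1,3-bis[(tert-butyldimethylsilyl)oxy]propan-2-yl}oxy)-3,5-dimethoxybenzaldehyde | O=Cc1cc(OC)c(O[C@H](CO[Si](C)(C)C(C)(C)C)[C@H](O[Si](C)(C)C(C)(C)C)c2ccc(OCc3ccccc3)cc2)c(OC)c1
F2 | step 10 | (2E)-1-[2,4-bis(benzyloxy)-6-hydroxyphenyl]-3-[4-({(1R,2R)-1-[4-(benzyloxy)phenyl]-1,3-bis[(tert-butyldimethylsilyl)oxy]propan-2-yl}oxy)-3,5-dimethoxyphenyl]prop-2-en-1-one | O=C(/C=C/c1cc(OC)c(O[C@H](CO[Si](C)(C)C(C)(C)C)[C@H](O[Si](C)(C)C(C)(C)C)c2ccc(OCc3ccccc3)cc2)c(OC)c1)c1c(O)cc(OCc2ccccc2)cc1OCc1ccccc1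
F3 | step 10 | (2R)-5,7-bis(benzyloxy)-2-[4-({(1R,2R)-1-[4-(benzyloxy)phenyl]-1,3-bis[(tert-butyldimethylsilyl)oxy]propan-2-yl}oxy)-3,5-dimethoxyphenyl]-2,3-dihydro-4H-chromen-4-one | COc1cc([C@H]2CC(=O)c3c(OCc4ccccc4)cc(OCc4ccccc4)cc3O2)cc(OC)c1O[C@H](CO[Si](C)(C)C(C)(C)C)[C@H](O[Si](C)(C)C(C)(C)C)c1ccc(OCc2ccccc2)cc1
F4 | step 8 | (1R)-1-[4-({(1R,2R)-1-[4-(benzyloxy)phenyl]-1,3-bis[(tert-butyldimethylsilyl)oxy]propan-2-yl}oxy)-3,5-dimethoxyphenyl]propane-1,3-diol | COc1cc([C@H](O)CCO)cc(OC)c1O[C@H](CO[Si](C)(C)C(C)(C)C)[C@H](O[Si](C)(C)C(C)(C)C)c1ccc(OCc2ccccc2)cc1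
F5 | step 8 | (3R)-3-[4-({(1R,2R)-1-[4-(benzyloxy)phenyl]-1,3-bis[(tert-butyldimethylsilyl)oxy]propan-2-yl}oxy)-3,5-dimethoxyphenyl]-3-hydroxypropyl 2,2-dimethylpropanoate | COc1cc([C@H](O)CCOC(=O)C(C)(C)C)cc(OC)c1O[C@H](CO[Si](C)(C)C(C)(C)C)[C@H](O[Si](C)(C)C(C)(C)C)c1ccc(OCc2ccccc2)cc1
F6 | step 8 | (3S)-3-[3,5-bis(benzyloxy)phenoxy]-3-[4-({(1R,2R)-1-[4-(benzyloxy)phenyl]-1,3-bis[(tert-butyldimethylsilyl)oxy]propan-2-yl}oxy)-3,5-dimethoxyphenyl]propyl 2,2-dimethylpropanoate | COc1cc([C@@H](Oc2cc(OCc3ccccc3)cc(OCc3ccccc3)c2)CCOC(=O)C(C)(C)C)cc(OC)c1O[C@H](CO[Si](C)(C)C(C)(C)C)[C@H](O[Si](C)(C)C(C)(C)C)c1ccc(OCc2ccccc2)cc1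
F7 | step 8 | (3S)-3-[3,5-bis(benzyloxy)phenoxy]-3-[4-({(1R,2R)-1-[4-(benzyloxy)phenyl]-1,3-bis[(tert-butyldimethylsilyl)oxy]propan-2-yl}oxy)-3,5-dimethoxyphenyl]propan-1-ol | COc1cc([C@@H](Oc2cc(OCc3ccccc3)cc(OCc3ccccc3)c2)CCO)cc(OC)c1O[C@H](CO[Si](C)(C)C(C)(C)C)[C@H](O[Si](C)(C)C(C)(C)C)c1ccc(OCc2ccccc2)cc1
F8 | step 3 | 2-(4-bromo-2,6-dimethoxyphenoxy)acetic acid | OC(=O)COc1c(OC)cc(Br)cc1OC
F9 | step 3 | (4S)-4-benzyl-3-[2-(4-bromo-2,6-dimethoxyphenoxy)acetyl]-1,3-oxazolidin-2-one | O=C(COc1c(OC)cc(Br)cc1OC)N1[C@@H](Cc2ccccc2)COC1=O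
F10 | step 3 | (4S)-4-benzyl-3-[(2S,3R)-3-[4-(benzyloxy)phenyl]-2-(4-bromo-2,6-dimethoxyphenoxy)-3-hydroxypropanoyl]-1,3-oxazolidin-2-one | COc1cc(Br)cc(OC)c1O[C@H](C(=O)N1[C@@H](Cc2ccccc2)COC1=O)[C@H](O)c1ccc(OCc2ccccc2)cc1
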